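Ring atoms are numbered C1 (bears the side chain), C2 (=CH), C3 (CH–OH), C4 (=CH), C5 (C–OMe), C6 (CH–OAc).
Retrosynthesis: C3–OH ⇐ silyl ether; C1=C2 ⇐ syn-elimination of a C1 selenoxide; C6–OAc ⇐ reduction of a C6 ketone; then C2–C3 and C4=C5 are cut together (conjugate addition plus aldol condensation) to an α-branched methoxymethyl vinyl ketone and silyloxyacetaldehyde; the enone is cut at C1–C6 (2-iodoalkene + methoxyacetaldehyde), and the iodide goes back through a homopropargylic acetate and (R)-1,2-epoxytridecane to (R)-epichlorohydrin and decylmagnesium bromide.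
Forward: the chain is joined first (C13 carbinol, alkyne, iodoalkene, enone); the only ring is then closed in one flask (step 7); selenation at C1, reduction and acetylation at C6, formation of C1=C2 and desilylation finish the route.
What makes the ring event possible: C5–C6 is a masked methoxymethyl ketone whose CH2 (C5) is acidic and lies 1,5 to the carbonyl carbon C4 of a glycolaldehyde unit (C3–C4), and C2 is the β-carbon of a vinyl ketone; the 2-methoxy enone that results is already the enol ether of the target.
Stereochemistry: the side-chain centre (R) comes from (R)-epichlorohydrin; C3 (S) from the (R)-prolinol silyl ether catalyst; C6 (S) from hydride delivery anti to the C1–Se bond, selenium having entered trans to the C3 oxygen.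
The C6 ketone is reduced before the second ring double bond is made, because a cyclohexa-2,5-dienone with a hydrogen on its saturated carbon would tautomerise to a phenol.

Key step: step 7

Assumption: 1, 2, 4, 9 and 12 are bought; the (R)-configured catalyst is expected to give (S) at C3 by the usual enamine shielding model, and its enantiomer would be used if the sense proved opposite.

Step 1
Reactants: 1 (R)-epichlorohydrin; 2 decylmagnesium bromide
Product: 3 (2R)-1-chlorotridecan-2-ol
Conditions: CuI (10 mol%), THF, −40 → 0 °C; 1 M HCl work-up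
Reagents that add atoms: none
Why: Copper-catalysed SN2 opening of the epoxide by the Grignard reagent at the unsubstituted ring carbon (epoxide alkylation) does not touch the stereocentre, which becomes the (R) carbinol of the side chain by descent from the chiral pool.

Step 2
Reactants: 3 (2R)-1-chlorotridecan-2-ol; 4 lithium acetylide–ethylenediamine complex
Product: 6 (4R)-pentadec-1-yn-4-ol, via (R)-1,2-epoxytridecane 5 (not isolated)
Conditions: 4 (3 equiv), DMSO, 0 °C → rt; water work-up
Reagents that add atoms: none
Why: The first equivalent of acetylide closes the chlorohydrin to epoxide 5 (intramolecular Williamson etherification, the C–O bond at the stereocentre is kept) and a second equivalent opens 5 at its terminal carbon (SN2 alkynylation of an epoxide), so the carbinol centre stays (R).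

Step 3
Reactants: 6 (4R)-pentadec-1-yn-4-ol
Product: 7 (4R)-pentadec-1-yn-4-yl acetate
Conditions: Ac2O, pyridine, DMAP (cat.), CH2Cl2, rt
Reagents that add atoms: acetic anhydride, CC(=O)OC(C)=O
Why: DMAP-catalysed acylation installs the side-chain acetate of the target early, where it also serves as the protecting group; the stereocentre is not involved.

Step 4
Reactants: 7 (4R)-pentadec-1-yn-4-yl acetate
Product: 8 (4R)-2-iodopentadec-1-en-4-yl acetate
Conditions: NaI, Me3SiCl, H2O (0.5 equiv), MeCN, rt
Reagents that add atoms: sodium iodide, [Na+].[I-]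
Why: Hydrogen iodide formed in the flask adds to the terminal alkyne in the Markovnikov sense (hydroiodination), giving the 2-iodo-1-alkene whose iodine-bearing carbon becomes C1 and whose methylene becomes C2.

Step 5
Reactants: 8 (4R)-2-iodopentadec-1-en-4-yl acetate; 9 methoxyacetaldehyde
Product: 10 (5R)-2-hydroxy-1-methoxy-3-methylidenehexadecan-5-yl acetate
Conditions: CrCl2 (4 equiv), NiCl2 (2 mol%), DMF, rt; water work-up
Reagents that add atoms: none
Why: Nozaki–Hiyama–Kishi coupling (nickel-catalysed C–I activation, transmetalation to chromium, carbonyl addition) forms the C1–C6 bond under neutral conditions that leave the acetate alone; the new carbinol centre arises as both epimers and is erased in step 6.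

Step 6
Reactants: 10 (5R)-2-hydroxy-1-methoxy-3-methylidenehexadecan-5-yl acetate
Product: 11 (5R)-1-methoxy-3-methylidene-2-oxohexadec-5-yl acetate
Conditions: Dess–Martin periodinane, CH2Cl2, 0 °C → rt
Reagents that add atoms: none
Why: Dess–Martin oxidation of the allylic alcohol gives the α-branched vinyl ketone without base, which matters because the product is a reactive Michael acceptor that is used at once.

Step 7
Reactants: 11 (5R)-1-methoxy-3-methylidene-2-oxohexadec-5-yl acetate; 12 (tert-butyldimethylsilyloxy)acetaldehyde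
Product: 15 (2R)-1-[(5S)-5-(tert-butyldimethylsilyloxy)-3-methoxy-2-oxocyclohex-3-en-1-yl]tridecan-2-yl acetate, via keto aldehyde 13 (not isolated), via aldol adduct 14 (not isolated)
Conditions: (R)-2-[diphenyl(trimethylsilyloxy)methyl]pyrrolidine (20 mol%), 4-nitrophenol (20 mol%), toluene, 4 °C; then p-TsOH·H2O (10 mol%), rt, same flask
Reagents that add atoms: none
Why: The amine and 12 give an E-enamine whose oxygen-bearing carbon (C3) adds to the terminal methylene (C2) of the cross-conjugated enone 11 on the face away from the diaryl(silyloxy)methyl group, and hydrolysis of the iminium gives keto aldehyde 13 with C3 set (S) by the catalyst. On addition of acid the enol of the methoxymethyl ketone (C5=C6) attacks the aldehyde carbon C4 in a 6-(enolendo)-exo-trig aldol closure to 14, and loss of water gives the conjugated 2-methoxy enone, so that C2–C3 and C4=C5 are made in one operation. The closest known reaction type is the amine-catalysed Michael addition of aldehydes to vinyl ketones followed by aldol condensation (Robinson-type annulation), and α-oxygenated aldehydes are known donors in such enamine additions. The step needs face selectivity at C3 (catalyst control), regioselective ring closure (only the C5 enol can close a six-membered ring, the C1 enol would give a four-membered one) and retention of the C3 configuration (the α-branched aldehyde 13 re-forms an enamine only slowly and the acid step is run at room temperature). The centre formed at C1 is not controlled, which is harmless because C1 is made trigonal again in steps 8 and 11.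

Step 8
Reactants: 15 (2R)-1-[(5S)-5-(tert-butyldimethylsilyloxy)-3-methoxy-2-oxocyclohex-3-en-1-yl]tridecan-2-yl acetate
Product: 17 (2R)-1-[(1S,5S)-5-(tert-butyldimethylsilyloxy)-3-methoxy-2-oxo-1-(phenylselanyl)cyclohex-3-en-1-yl]tridecan-2-yl acetate, via lithium dienolate 16 (not isolated)
Conditions: LiN(SiMe3)2 (1.05 equiv), THF, −78 °C; then PhSeCl, −78 °C
Reagents that add atoms: benzeneselenenyl chloride, Cl[Se]c1ccccc1
Why: Kinetic deprotonation of the enone at its only α'-hydrogen (C1) gives the cross-conjugated dienolate without touching the γ-hydrogen at C3, and carbon selenenylation (α-selenenylation of a ketone enolate) should occur anti to the C3 silyloxy group as is usual for 4-substituted cyclohexenone enolates, so both C1 epimers of 15 converge on one selenide.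

Step 9
Reactants: 17 (2R)-1-[(1S,5S)-5-(tert-butyldimethylsilyloxy)-3-methoxy-2-oxo-1-(phenylselanyl)cyclohex-3-en-1-yl]tridecan-2-yl acetate
Product: 18 (2R)-1-[(1S,2R,5S)-5-(tert-butyldimethylsilyloxy)-2-hydroxy-3-methoxy-1-(phenylselanyl)cyclohex-3-en-1-yl]tridecan-2-yl acetate
Conditions: NaBH4, CeCl3·7H2O, MeOH, −78 °C
Reagents that add atoms: none
Why: Luche reduction adds hydride 1,2 to the enone carbonyl anti to the axial C–Se bond (the usual course for α-heteroatom ketones), which places the hydroxyl cis to selenium and hence trans to the C3 silyloxy group, the configuration needed at C6.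

Step 10
Reactants: 18 (2R)-1-[(1S,2R,5S)-5-(tert-butyldimethylsilyloxy)-2-hydroxy-3-methoxy-1-(phenylselanyl)cyclohex-3-en-1-yl]tridecan-2-yl acetate
Product: 19 (2R)-1-[(1S,2R,5S)-2-acetoxy-5-(tert-butyldimethylsilyloxy)-3-methoxy-1-(phenylselanyl)cyclohex-3-en-1-yl]tridecan-2-yl acetate
Conditions: Ac2O, pyridine, DMAP (cat.), CH2Cl2, 0 °C → rt
Reagents that add atoms: acetic anhydride, CC(=O)OC(C)=O
Why: DMAP-catalysed acylation of the hindered secondary alcohol gives the C6 acetate of the target without touching a stereocentre.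

Step 11
Reactants: 19 (2R)-1-[(1S,2R,5S)-2-acetoxy-5-(tert-butyldimethylsilyloxy)-3-methoxy-1-(phenylselanyl)cyclohex-3-en-1-yl]tridecan-2-yl acetate
Product: 21 (2R)-1-[(3S,6S)-6-acetoxy-3-(tert-butyldimethylsilyloxy)-5-methoxycyclohexa-1,4-dien-1-yl]tridecan-2-yl acetate, via selenoxide 20 (not isolated)
Conditions: 30% H2O2, pyridine, CH2Cl2, 0 °C → rt
Reagents that add atoms: none
Why: Oxidation of the selenide and syn-elimination of the selenoxide (selenoxide elimination) removes the cis hydrogen at C2 to give C1=C2, the hydrogen at C6 being trans to selenium and on an oxygen-bearing carbon and the endocyclic course being the one known for 2-alkyl-2-selanyl cycloalkanone derivatives; pyridine traps the selenenic acid.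

Step 12
Reactants: 21 (2R)-1-[(3S,6S)-6-acetoxy-3-(tert-butyldimethylsilyloxy)-5-methoxycyclohexa-1,4-dien-1-yl]tridecan-2-yl acetate
Product: 22 (2R)-1-[(3S,6S)-6-acetoxy-3-hydroxy-5-methoxycyclohexa-1,4-dien-1-yl]tridecan-2-yl acetate
Conditions: Bu4NF, AcOH (1:1), THF, 0 °C
Reagents that add atoms: none
Why: Fluoride cleavage of the silyl ether buffered with acetic acid (desilylation) frees the C3 hydroxyl without acid or strong base, so the two acetates, the methyl enol ether and the bis-allylic alcohol, which would aromatise by loss of water or acetic acid under harsher conditions, are kept.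

Compound list
1 | (R)-epichlorohydrin | ClC[C@H]1CO1 | starting material
2 | decylmagnesium bromide | CCCCCCCCCC[Mg]Br | starting material
3 | (2R)-1-chlorotridecan-2-ol | CCCCCCCCCCC[C@@H](O)CCl | intermediate
4 | lithium acetylide–ethylenediamine complex | [Li]C#C.NCCN | starting material
5 | (R)-1,2-epoxytridecane | CCCCCCCCCCC[C@@H]1CO1 | intermediate (not isolated)
6 | (4R)-pentadec-1-yn-4-ol | CCCCCCCCCCC[C@@H](O)CC#C | intermediate
7 | (4R)-pentadec-1-yn-4-yl acetate | CCCCCCCCCCC[C@@H](OC(C)=O)CC#C | intermediate
8 | (4R)-2-iodopentadec-1-en-4-yl acetate | CCCCCCCCCCC[C@@H](OC(C)=O)CC(I)=C | intermediate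
9 | methoxyacetaldehyde | COCC=O | starting material
10 | (5R)-2-hydroxy-1-methoxy-3-methylidenehexadecan-5-yl acetate (both C2 epimers) | CCCCCCCCCCC[C@@H](OC(C)=O)CC(=C)C(O)COC | intermediate
11 | (5R)-1-methoxy-3-methylidene-2-oxohexadec-5-yl acetate | CCCCCCCCCCC[C@@H](OC(C)=O)CC(=C)C(=O)COC | intermediate
12 | (tert-butyldimethylsilyloxy)acetaldehyde | O=CCO[Si](C)(C)C(C)(C)C | starting material
13 | (5R)-3-[(2S)-2-(tert-butyldimethylsilyloxy)-3-oxopropyl]-1-methoxy-2-oxohexadecan-5-yl acetate (both C3 epimers) | CCCCCCCCCCC[C@@H](OC(C)=O)CC(C[C@H](O[Si](C)(C)C(C)(C)C)C=O)C(=O)COC | intermediate (not isolated)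
14 | (2R)-1-[(5S)-5-(tert-butyldimethylsilyloxy)-4-hydroxy-3-methoxy-2-oxocyclohexyl]tridecan-2-yl acetate (diastereomers at ring C1, C3, C4) | CCCCCCCCCCC[C@@H](OC(C)=O)CC1C[C@H](O[Si](C)(C)C(C)(C)C)C(O)C(OC)C1=O | intermediate (not isolated)
15 | (2R)-1-[(5S)-5-(tert-butyldimethylsilyloxy)-3-methoxy-2-oxocyclohex-3-en-1-yl]tridecan-2-yl acetate (both ring C1 epimers) | CCCCCCCCCCC[C@@H](OC(C)=O)CC1C[C@H](O[Si](C)(C)C(C)(C)C)C=C(OC)C1=O | intermediate
16 | lithium (4S)-2-[(2R)-2-acetoxytridecyl]-4-(tert-butyldimethylsilyloxy)-6-methoxycyclohexa-1,5-dien-1-olate | CCCCCCCCCCC[C@@H](OC(C)=O)CC1=C(O[Li])C(OC)=C[C@@H](O[Si](C)(C)C(C)(C)C)C1 | intermediate (not isolated)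
17 | (2R)-1-[(1S,5S)-5-(tert-butyldimethylsilyloxy)-3-methoxy-2-oxo-1-(phenylselanyl)cyclohex-3-en-1-yl]tridecan-2-yl acetate | CCCCCCCCCCC[C@@H](OC(C)=O)C[C@]1([Se]c2ccccc2)C[C@H](O[Si](C)(C)C(C)(C)C)C=C(OC)C1=O | intermediate
18 | (2R)-1-[(1S,2R,5S)-5-(tert-butyldimethylsilyloxy)-2-hydroxy-3-methoxy-1-(phenylselanyl)cyclohex-3-en-1-yl]tridecan-2-yl acetate | CCCCCCCCCCC[C@@H](OC(C)=O)C[C@]1([Se]c2ccccc2)C[C@H](O[Si](C)(C)C(C)(C)C)C=C(OC)[C@H]1O | intermediate
19 | (2R)-1-[(1S,2R,5S)-2-acetoxy-5-(tert-butyldimethylsilyloxy)-3-methoxy-1-(phenylselanyl)cyclohex-3-en-1-yl]tridecan-2-yl acetate | CCCCCCCCCCC[C@@H](OC(C)=O)C[C@]1([Se]c2ccccc2)C[C@H](O[Si](C)(C)C(C)(C)C)C=C(OC)[C@H]1OC(C)=O | intermediate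
20 | (2R)-1-[(1S,2R,5S)-2-acetoxy-5-(tert-butyldimethylsilyloxy)-3-methoxy-1-(phenylseleninyl)cyclohex-3-en-1-yl]tridecan-2-yl acetate | CCCCCCCCCCC[C@@H](OC(C)=O)C[C@]1([Se](=O)c2ccccc2)C[C@H](O[Si](C)(C)C(C)(C)C)C=C(OC)[C@H]1OC(C)=O | intermediate (not isolated)
21 | (2R)-1-[(3S,6S)-6-acetoxy-3-(tert-butyldimethylsilyloxy)-5-methoxycyclohexa-1,4-dien-1-yl]tridecan-2-yl acetate | CCCCCCCCCCC[C@H](CC1=C[C@H](O[Si](C)(C)C(C)(C)C)C=C(OC)[C@H]1OC(C)=O)OC(C)=O | intermediate
22 | (2R)-1-[(3S,6S)-6-acetoxy-3-hydroxy-5-methoxycyclohexa-1,4-dien-1-yl]tridecan-2-yl acetate | CCCCCCCCCCC[C@H](CC1=C[C@H](O)C=C(OC)[C@H]1OC(C)=O)OC(C)=O | target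

Total step count: 12. Longest linear sequence: 12 steps (from 1).

Steps most likely to fail, in this order: 7, 11, 9.

Step 7. The conjugate addition may be slow on the α-branched, polymerisable enone 11, and the C3 centre of 13 may be partly lost by re-enolisation before the ring closes. The fallback introduces the side chain after the annulation by enolate alkylation instead of carrying it in the enone. It sets out from 3 and 12 and comes back at 15. 3 is closed with NaOH to the epoxide 5, which is now isolated. The unbranched vinyl ketone 1-methoxybut-3-en-2-one F1 (from N-methoxy-N-methyl-2-methoxyacetamide and vinylmagnesium bromide) is annulated with 12 under the conditions of step 7, a case well inside the studied range of that reaction, to give (4S)-4-(tert-butyldimethylsilyloxy)-2-methoxycyclohex-2-en-1-one F2. The kinetic lithium enolate of F2 (LiN(SiMe3)2, THF, −78 °C) opens 5 at its terminal carbon in the presence of BF3·OEt2 to give (4S)-4-(tert-butyldimethylsilyloxy)-6-[(2R)-2-hydroxytridecyl]-2-methoxycyclohex-2-en-1-one F3, and acetylation (Ac2O, pyridine, DMAP) returns to 15.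

Step 11. Syn-elimination may run toward the side-chain methylene and give the exocyclic alkene, and selenenic acid may add to the enol ether. The fallback carries the C1=C2 bond from the start through a cyclobutenone ring expansion, so no late elimination is needed. It sets out from 7 and comes back at 21. [2+2] cycloaddition of 7 with dichloroketene (Cl3CCOCl, Zn–Cu couple, Et2O) would give (2R)-1-(4,4-dichloro-3-oxocyclobut-1-en-1-yl)tridecan-2-yl acetate F4, and zinc in acetic acid with TMEDA would remove both chlorines to give (2R)-1-(3-oxocyclobut-1-en-1-yl)tridecan-2-yl acetate F5. Heated with tert-butyldimethyl(vinyloxy)silane in toluene, F5 should open to the vinylketene (5R)-3-methylidene-1-oxohexadec-1-en-5-yl acetate F6, which adds the enol ether across its C=C bond to give (4R)-2-[2-(tert-butyldimethylsilyloxy)-4-oxocyclobutyl]pentadec-1-en-4-yl acetate F7. A 1,3-acyl shift of F7 then gives the cyclohex-3-enone (2R)-1-[(3R)-3-(tert-butyldimethylsilyloxy)-5-oxocyclohex-1-en-1-yl]tridecan-2-yl acetate F8, in which C1=C2 is already in place; this cascade is not face-selective with respect to the side chain, so the C3 epimer has to be removed by chromatography. α-Acetoxylation at the doubly activated C6 with Pb(OAc)4 should give (2R)-1-[(3R,6S)-6-acetoxy-3-(tert-butyldimethylsilyloxy)-5-oxocyclohex-1-en-1-yl]tridecan-2-yl acetate F9. Ketalisation (MeOSiMe3, cat. Me3SiOTf, −78 °C) gives (2R)-1-[(3R,6S)-6-acetoxy-3-(tert-butyldimethylsilyloxy)-5,5-dimethoxycyclohex-1-en-1-yl]tridecan-2-yl acetate F10, and elimination of methanol toward C4 (Me3SiOTf, iPr2NEt) returns to 21.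

Step 9. Hydride may be delivered with poor facial selectivity, or step 8 may give both selenide epimers so that substrate control fails. The fallback replaces substrate control by reagent control. It sets out from 17 and comes back at 18: reduction with catecholborane and (S)-2-methyl-CBS-oxazaborolidine (CBS reduction), in which the quaternary C1 acts as the large group, fixes C6 whatever the configuration at C1, which is erased in step 11. No new compound is made.

Further compounds
F1 | step 7 | 1-methoxybut-3-en-2-one | COCC(=O)C=C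
F2 | step 7 | (4S)-4-(tert-butyldimethylsilyloxy)-2-methoxycyclohex-2-en-1-one | COC1=C[C@@H](O[Si](C)(C)C(C)(C)C)CCC1=O
F3 | step 7 | (4S)-4-(tert-butyldimethylsilyloxy)-6-[(2R)-2-hydroxytridecyl]-2-methoxycyclohex-2-en-1-one | CCCCCCCCCCC[C@@H](O)CC1C[C@H](O[Si](C)(C)C(C)(C)C)C=C(OC)C1=O
F4 | step 11 | (2R)-1-(4,4-dichloro-3-oxocyclobut-1-en-1-yl)tridecan-2-yl acetate | CCCCCCCCCCC[C@@H](OC(C)=O)CC1=CC(=O)C1(Cl)Cl
F5 | step 11 | (2R)-1-(3-oxocyclobut-1-en-1-yl)tridecan-2-yl acetate | CCCCCCCCCCC[C@@H](OC(C)=O)CC1=CC(=O)C1
F6 | step 11 | (5R)-3-methylidene-1-oxohexadec-1-en-5-yl acetate | CCCCCCCCCCC[C@@H](OC(C)=O)CC(=C)C=C=O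
F7 | step 11 | (4R)-2-[2-(tert-butyldimethylsilyloxy)-4-oxocyclobutyl]pentadec-1-en-4-yl acetate | CCCCCCCCCCC[C@@H](OC(C)=O)CC(=C)C1C(O[Si](C)(C)C(C)(C)C)CC1=O
F8 | step 11 | (2R)-1-[(3R)-3-(tert-butyldimethylsilyloxy)-5-oxocyclohex-1-en-1-yl]tridecan-2-yl acetate | CCCCCCCCCCC[C@@H](OC(C)=O)CC1=C[C@H](O[Si](C)(C)C(C)(C)C)CC(=O)C1
F9 | step 11 | (2R)-1-[(3R,6S)-6-acetoxy-3-(tert-butyldimethylsilyloxy)-5-oxocyclohex-1-en-1-yl]tridecan-2-yl acetate | CCCCCCCCCCC[C@@H](OC(C)=O)CC1=C[C@H](O[Si](C)(C)C(C)(C)C)CC(=O)[C@H]1OC(C)=O
F10 | step 11 | (2R)-1-[(3R,6S)-6-acetoxy-3-(tert-butyldimethylsilyloxy)-5,5-dimethoxycyclohex-1-en-1-yl]tridecan-2-yl acetate | CCCCCCCCCCC[C@@H](OC(C)=O)CC1=C[C@H](O[Si](C)(C)C(C)(C)C)CC(OC)(OC)[C@H]1OC(C)=O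
F0 | step 9 | none | none
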